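**Plan**
Retrosynthesis: the pyridone ring is cut at N1–C2, then at C4–C3 and C4a–C4, which leaves 2-iodo-N-methylaniline 1, carbon monoxide 2 and 1-heptadecyne 3.
Enabling feature: C4 is a carbonyl carbon lying between the benzo carbon C4a and C3 of the N1–C2=C3 enaminone unit. C4 can therefore enter as CO and C3/C2 as the two sp carbons of a terminal alkyne whose chain becomes the C2 pentadecyl group, while N1 sits ortho to C4a and can close onto C2.
Forward: in one pot, Pd/Cu carbonylative coupling joins 1, 2 and 3 to ynone 4 (C4a–C4 and C4–C3). Diethylamine then adds to give enaminone 5, and N1 closes onto C2 to form the only new ring, the pyridone of quinolone 6.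
Stereochemistry: none to set; 6 is achiral and has no stereogenic double bond.

Key step: step 1

Assumption: the target has no stereocentre, so "single enantiomer" is read as the one achiral compound of the given SMILES; 1, 2 and 3 are taken as catalogue chemicals.

Step 1
Reactants: 1 2-iodo-N-methylaniline; 2 carbon monoxide; 3 1-heptadecyne
Product: 6 1-methyl-2-pentadecyl-4(1H)-quinolone, via ynone 4 (not isolated), via enaminone 5 (not isolated)
Conditions: PdCl2(PPh3)2 (2 mol%), CuI (2 mol%), CO (3 bar), Et3N (3 equiv), degassed THF, rt; then vent, Et2NH (5 equiv), 80 °C (sealed)
Reagents that add atoms: none
Why: Carbonylative Sonogashira coupling followed by amine-relayed aza-Michael closure: Pd(0) inserts into the C–I bond of 1, CO migratory insertion gives the aroyl-palladium iodide, copper(I) heptadecynide transmetalates, and reductive elimination forms C4a–C4 and C4–C3 in ynone 4. Diethylamine then adds to the ynone β-carbon to give enaminone 5, whose N-methylamino group attacks the same carbon and expels diethylamine again, forming N1–C2. The closest known reaction type is the palladium-catalysed carbonylative annulation of 2-iodoanilines with terminal alkynes, which gives 2-substituted 4-quinolones through amine-mediated cyclisation of the ortho-aminoaryl ynone. The one ring closes in a formal 6-endo-dig sense at the ynone, realised as a 6-endo-trig addition–elimination on 5, with the aromatic 4-pyridone as thermodynamic sink; no stereocentre is created. The step needs alkyne capture of the aroyl-palladium to outrun N-acylation and CO-free coupling, and 6-endo closure to outrun 5-exo closure. The substrate and staging should secure this: the ortho N-methylamino nitrogen is hindered and conjugated (in 4 also hydrogen-bonded to the carbonyl), the only other amine in the first stage is tertiary, CO pressure and the electron-rich aryl group favour insertion before transmetalation, and in 5 only the β-carbon is electrophilic.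

**Compound list**
1 | 2-iodo-N-methylaniline | CNc1ccccc1I | starting material
2 | carbon monoxide | [C-]#[O+] | starting material
3 | 1-heptadecyne (heptadec-1-yne) | C#CCCCCCCCCCCCCCCC | starting material
4 | 1-[2-(methylamino)phenyl]octadec-2-yn-1-one | CCCCCCCCCCCCCCCC#CC(=O)c1ccccc1NC | intermediate
5 | (E)-3-(diethylamino)-1-[2-(methylamino)phenyl]octadec-2-en-1-one (either alkene geometry closes) | CCN(CC)/C(CCCCCCCCCCCCCCC)=C/C(=O)c1ccccc1NC | intermediate
6 | 1-methyl-2-pentadecyl-4(1H)-quinolone | CCCCCCCCCCCCCCCc1cc(=O)c2ccccc2n1C | target

Total step count: 1 (one pot, two stages).
Longest linear sequence: 1 step.

**Steps most likely to fail**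
The route has a single step, so only step 1 can be ranked.

Step 1: the aroyl-palladium species may be diverted before it meets the acetylide. The possible diversions are coupling without CO uptake, acyl transfer to an aniline nitrogen and oxidative dimerisation of the alkyne. The ynone may also close prematurely in the 5-exo sense under the metal catalysts before diethylamine is added.

Fallback, setting out from 3 and returning at 4: the alkyne 3 would be deprotonated with n-BuLi in THF at −78 °C. The lithium acetylide (about 2.5 equiv, since the N–H consumes base) would be added to N-methoxy-N-methyl-2-(methylamino)benzamide F1. F1 would be prepared beforehand from commercial N-methylisatoic anhydride and N,O-dimethylhydroxylamine hydrochloride (Et3N, EtOH, reflux). This Weinreb ketone synthesis should give ynone 4, now isolated in the absence of palladium, copper and CO. The route is rejoined at 4, which would be heated with Et2NH at 80 °C to pass through 5 to 6 as in the second stage of step 1.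

**Further compounds**
F1 | step 1 | N-methoxy-N-methyl-2-(methylamino)benzamide | CNc1ccccc1C(=O)N(C)OC
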